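Start from a one-step world, in which G and X go to L and Q and nothing happens next.

    G + X ⇌ L + Q (K1 = 0.59, k1 = 2.3 M⁻¹ min⁻¹)
    G + L → G.L (k2 = 2.4 M⁻¹ min⁻¹)
    L + Q → L.Q (k3 = 0.58 M⁻¹ min⁻¹)

common to all: G 0.40 M; time 10 min
- Thursday's: X 1.00 equiv
- Friday's: X 3.00 equiv

* which of these there is most of at the end, counted by the G in it, Thursday's (L / G / G.L / L.Q)
* which of these there is most of at the end, counted by the G in it, Friday's (L / G / G.L / L.Q)
* how much there is at the end of the one of these that leads, in percent of the G charged: Thursday's
* how much there is at the end of the one of these that leads, in percent of the G charged: Friday's

With the first equilibrium by itself, [L][Q]/([G][X]) comes to 0.59. Thursday's equal charges make [L]/[G] the root of that constant, so a fraction 43.4% of G turns over, which leaves [G] = 0.226 M and [Q] = 0.174 M. Friday's 3.00 equiv of X needs the quadratic, which gives 67.2%, so [G] = 0.131 M and [Q] = 0.269 M.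

Now add G + L. On Thursday's, with the other concentrations as charged, the half-life of L by this step is 0.72 min, about the same as the half-life of G by the forward direction of the first step, 0.75 min, so L goes on while it is being made, and the one-step state serves here as a reference for the reckoning, not as a state the flask stands in. Then add L + Q, which competes for the same L. The rate of G + L over the rate of L + Q is 2.4[G] over 0.58[Q], the split or selectivity factor, in which [L] cancels. Reckoned on the one-step concentrations, Thursday's split is 5.39, and Friday's is lower at 2.02.

Each G.L holds two G and each L.Q holds one, so G.L takes 2S/(2S+1) of the G in these two products, where S is the split. That gives 91.5% on Thursday's and 80.2% on Friday's. But G.L eats G, so put that answer back and go round once more: hold [Q] and take [G] at half its one-step value, as a mean over the drain. The share becomes S/(S+1), which is 84.3% on Thursday's and 66.9% on Friday's. I commit to G.L leading both flasks, a little under those figures, since some G and L remain; this reckoning gives no closer amount.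

The forecast also names G.L on Thursday's and G.L on Friday's, at 74% and 62%, saying “the L it gives is then drained mostly by the fast reaction with leftover G”.

The flask gives G.L at 73.3% on Thursday's and 61.3% on Friday's. L.Q stands at 11.6% and 26.1%, so G.L holds 86.3% and 70.1% of the two products, against the second round's 84.3% and 66.9%. Thursday's neighbour charged with 0.10 M of G keeps the equal charges, so its one-step split is again 5.39. It ends with G.L at 48.2% and L.Q at 4.49%, a share of 91.5%, close to the first round's 91.5%, with 29% of its G still free.

The numbers are made up.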